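The constants were set for the occasion, and the outcome is calculated.

Late in the run I expected c(D) to have died away, so the state of the flask would be read from the fraction of G left, g, and I reckoned with that fraction.

    D ⇌ J, rate k1*([D] - [J]/K1) per volume of the first phase (K1 = 0.32, k1 = 0.228 s⁻¹)
    D + G.D → L (k2 = 24.3 L mol⁻¹ s⁻¹)
    2 D → D2 (k3 = 126 L mol⁻¹ s⁻¹)
    G + D → G.D (k4 = 133 L mol⁻¹ s⁻¹)
    D + G.D → D.G.D (k5 = 52.3 L mol⁻¹ s⁻¹)

G 2.0 mM; J 4.00 equiv; time 80 s; volume of the second phase over the first 1.0

- for a step with 2 of a species take k times the square, and two of it per event
- in the second phase: J; everything else is in the first
- charges count per volume of the first phase; a concentration in a rate is the amount of a species over the volume of its own phase; every rate counts per litre of the first phase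
- run time (flask): 80 s

- south-west: doubling the amount of J, all else as stated
- south: doubling the transfer coefficient of step 1, all else as stated

* how much G.D there is at 80 s, in percent of the G charged
* the change that raises the amount of G.D at 80 s, in percent of the G charged most ("none" if none brings more than 2 percentage points) (south-west / south / none)
* amount of G.D at 80 s, in percent of the G charged, after south-west

G and G.D meet the same D, so dividing their rates removes time. I named the selectivity factor s, the constant for losing G.D by both paths over the constant for making it, 0.576. Then c(G.D)/c(G, charged) = (g^s − g)/(1 − s).

Next I needed g, and −ln g is the G constant times the integral of c(D) over time. At equal concentrations D spends itself on itself faster than on G, so I first let dimerisation alone balance the inflow from J. That gave −ln g = 1.78, so g = 16.9% and G.D = 44.9%.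

The weak link was the return of D into J. While dimerisation drains D, each e-fold of falling c(D) adds 0.169 to −ln g, and I guessed 2.3 e-folds of that kind. So I put g at 11.5% and G.D at 40.7%, which I held to. Scaling the first term as the root of J over the transfer coefficient gave 31.4% for south-west and 45.9% for south, so I chose south.

The forecast gave 40.7% (range 38.5% to 43%), 34% after south-west, and south, on the ground that doubling the transfer coefficient “wastes more D to dimer”. Its south-west figure stood above mine.

The flask gave 40.2%, south, and 24.5% after south-west, lower than the forecast by 9.5 percentage points. G.D still stood at 40.1% after 800 s. With 11% of G left, the rule gives 40.2%.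

In the neighbour flask with 5.0 mM of G, 6.0% of G was left, and the rule gives 32.5%. The simulation gives 32.5%.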